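Ring C of the upper (guibourtinidol) unit is disconnected at O1–C8a and at C3–C4. A β-oxido alkyllithium that already holds C2 in the correct configuration (O1–C2–C3) adds through C3 to a diaryl ketone whose carbonyl carbon is C4 and which already carries C8 of the benzyl-protected epiafzelechin unit; the C2 alkoxide then displaces fluoride from C8a of ring A. One operation thus builds ring C onto the preformed interflavan C4–C8 bond. It exploits that C4 sits between ring D and the ortho pair C4a/C8a of ring A. Dehydration and hydroboration anti to the C2 aryl group then set C3 and C4.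

Key step: step 6

Assumption: (−)-epiafzelechin 1, the acid 4 and the chloroketone 9 are taken as purchasable; 1 supplies the two stereocentres of the lower unit, which no later step touches.

Labels: flavan numbering is used. Rings A (benzo), C (pyran) and B (4-hydroxyphenyl) belong to the upper unit; ring D is the benzo ring of the lower (epiafzelechin) unit. The target is guibourtinidol-(4α→8)-epiafzelechin: upper unit 2R,3S,4S (2,3-trans-3,4-trans), lower unit 2R,3R.

Step 1
Reactants: 1 (−)-epiafzelechin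
Product: 2 tetra-O-benzyl-epiafzelechin
Conditions: BnBr (5 equiv), NaH (5 equiv), n-Bu4NI (cat.), DMF, 0 °C → rt
Reagents that add atoms: benzyl bromide, BrCc1ccccc1
Why: Williamson etherification of the three phenoxides and the 3-alkoxide, in which alkylation at 0 °C should outrun any base-induced epimerisation at C2, so no stereocentre is touched.

Step 2
Reactants: 2 tetra-O-benzyl-epiafzelechin
Product: 3 8-bromo-tetra-O-benzyl-epiafzelechin
Conditions: NBS (1.0 equiv), CH2Cl2, −78 °C → rt
Reagents that add atoms: N-bromosuccinimide, O=C1CCC(=O)N1Br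
Why: Electrophilic aromatic bromination, which should occur at C8 because this is the most nucleophilic position of the phloroglucinol-type ring D (ahead of C6 and far ahead of the 4-benzyloxyphenyl ring).

Step 3
Reactants: 4 4-(benzyloxy)-2-fluorobenzoic acid
Product: 6 4-(benzyloxy)-2-fluoro-N-methoxy-N-methylbenzamide, via acyl imidazole 5 (not isolated)
Conditions: CDI (1.1 equiv), CH2Cl2, rt; then MeNH(OMe)·HCl (1.2 equiv), rt
Reagents that add atoms: N,O-dimethylhydroxylamine hydrochloride, CNOC.Cl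
Why: Amide formation through an acyl imidazole, in which the hydroxylamine displaces imidazole to give the Weinreb amide.

Step 4
Reactants: 3 8-bromo-tetra-O-benzyl-epiafzelechin; 6 4-(benzyloxy)-2-fluoro-N-methoxy-N-methylbenzamide
Product: 8 diaryl ketone (2-fluoro-4-benzyloxyphenyl flavan-8-yl ketone), via 8-lithio flavan 7 (not isolated)
Conditions: n-BuLi (1.05 equiv), THF, −78 °C; then 6, −78 → 0 °C; H2O
Reagents that add atoms: none
Why: Bromine–lithium exchange followed by Weinreb ketone synthesis, in which the N-methoxy-N-methyl amide should stop the addition at the ketone stage and the flavan stereocentres are not involved.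

Step 5
Reactants: 9 1-[4-(benzyloxy)phenyl]-2-chloroethanone
Product: 10 (1R)-1-[4-(benzyloxy)phenyl]-2-chloroethanol
Conditions: RuCl(p-cymene)[(S,S)-TsDPEN] (1 mol%), HCO2H/Et3N (5:2), EtOAc, rt
Reagents that add atoms: none
Why: Noyori-type asymmetric transfer hydrogenation of an α-chloro aryl ketone, in which the (S,S)-configured catalyst should deliver hydride to the face that gives the (R)-chlorohydrin and so sets the future C2 of the upper unit.

Step 6
Reactants: 10 (1R)-1-[4-(benzyloxy)phenyl]-2-chloroethanol; 8 diaryl ketone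
Product: 13 (2S,4RS)-2,4-diarylchroman-4-ol (ring C closed on the lower unit), via dilithio alkoxide 11 (not isolated), via open-chain dialkoxide 12 (not isolated)
Conditions: 10 (1.5 equiv), n-BuLi (1.5 equiv), THF, −78 °C; lithium naphthalenide LiC10H8 (3.0 equiv), −78 °C; 8 (1.0 equiv), −78 → −20 °C; KOt-Bu (3 equiv), DMPU, 60 °C; H2O
Reagents that add atoms: none
Why: Chlorine–lithium exchange on the lithium alkoxide of 10 by the arene radical anion gives the β-oxido alkyllithium 11, whose carbanion carbon C3 adds 1,2 to the non-enolisable ketone 8 (C3–C4), and after exchange to the potassium alkoxide O1 displaces fluoride at C8a by addition–elimination (O1–C8a). The closest known reaction types are the addition of β-oxido organolithiums (from chlorohydrins) to ketones and the base-mediated intramolecular SNAr of 3-(2-fluoroaryl)propan-1-olates to chromans. Ring C closes in the 6-exo-trig mode on the aromatic carbon C8a, and the tertiary C4 alkoxide cannot compete because it would have to form a four-membered ring. C2 is carried in unchanged from 10 since no bond to it is broken, while the new C4 carbinol centre forms without control and is erased in step 7. The step needs attack of the carbanion on the carbonyl group in preference to the C–F bond and the benzyl ethers, which the low temperature and the absence of α-hydrogens in 8 should secure, and it needs a single site for the oxygen, which is given because fluorine sits only at C8a, ortho to C4a and meta to the 7-benzyloxy group.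

Step 7
Reactants: 13 (2S,4RS)-2,4-diarylchroman-4-ol
Product: 14 (2S)-2,4-diaryl-2H-chromene (4-aryl-flav-3-ene)
Conditions: Burgess reagent (1.5 equiv), THF, rt → 50 °C, dark
Reagents that add atoms: none
Why: Burgess dehydration (syn-elimination of the tertiary sulfamate ester), which can only give the C3=C4 alkene because the sole β-hydrogens are on C3, removes the uncontrolled C4 centre and, being neutral and run in the dark, should keep C2 from racemising by ring opening.

Step 8
Reactants: 14 (2S)-2,4-diaryl-2H-chromene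
Product: 16 hexa-O-benzyl guibourtinidol-(4α→8)-epiafzelechin, via alkylborane 15 (not isolated)
Conditions: BH3·THF (3 equiv), THF, 0 °C → rt; then 3 M NaOH, 30% H2O2, 0 °C → rt
Reagents that add atoms: hydrogen peroxide, OO
Why: Hydroboration–oxidation, in which borane should add syn with boron at the non-benzylic C3 from the face opposite the C2 aryl group (2,3-trans) and hydrogen at C4 on that same face (C4 aryl trans to the C3 oxygen), and oxidation with retention then gives the 2,3-trans-3,4-trans alcohol.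

Step 9
Reactants: 16 hexa-O-benzyl guibourtinidol-(4α→8)-epiafzelechin
Product: 17 guibourtinidol-(4α→8)-epiafzelechin (target)
Conditions: H2 (1 atm), Pd(OH)2/C, THF/MeOH/H2O, rt
Reagents that add atoms: none
Why: Hydrogenolysis of the six benzyl ethers under neutral conditions, which should leave the interflavan bond, the benzylic C2–O bonds and all five stereocentres untouched.

Compound list
1 | (−)-epiafzelechin, (2R,3R)-2-(4-hydroxyphenyl)chroman-3,5,7-triol | Oc1cc(O)c2c(c1)O[C@H](c1ccc(O)cc1)[C@H](O)C2 | starting material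
2 | (2R,3R)-3,5,7-tris(benzyloxy)-2-[4-(benzyloxy)phenyl]chroman | C(Oc1cc(OCc2ccccc2)c2c(c1)O[C@H](c1ccc(OCc3ccccc3)cc1)[C@H](OCc1ccccc1)C2)c1ccccc1 | intermediate
3 | (2R,3R)-3,5,7-tris(benzyloxy)-2-[4-(benzyloxy)phenyl]-8-bromochroman | C(Oc1cc(OCc2ccccc2)c2c(c1Br)O[C@H](c1ccc(OCc3ccccc3)cc1)[C@H](OCc1ccccc1)C2)c1ccccc1 | intermediate
4 | 4-(benzyloxy)-2-fluorobenzoic acid | OC(=O)c1ccc(OCc2ccccc2)cc1F | starting material
5 | [4-(benzyloxy)-2-fluorophenyl](1H-imidazol-1-yl)methanone | O=C(c1ccc(OCc2ccccc2)cc1F)n1ccnc1 | intermediate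
6 | 4-(benzyloxy)-2-fluoro-N-methoxy-N-methylbenzamide | CON(C)C(=O)c1ccc(OCc2ccccc2)cc1F | intermediate
7 | [(2R,3R)-3,5,7-tris(benzyloxy)-2-[4-(benzyloxy)phenyl]chroman-8-yl]lithium | [Li]c1c(OCc2ccccc2)cc(OCc2ccccc2)c2c1O[C@H](c1ccc(OCc3ccccc3)cc1)[C@H](OCc1ccccc1)C2 | intermediate
8 | [4-(benzyloxy)-2-fluorophenyl][(2R,3R)-3,5,7-tris(benzyloxy)-2-[4-(benzyloxy)phenyl]chroman-8-yl]methanone | O=C(c1ccc(OCc2ccccc2)cc1F)c1c(OCc2ccccc2)cc(OCc2ccccc2)c2c1O[C@H](c1ccc(OCc3ccccc3)cc1)[C@H](OCc1ccccc1)C2 | intermediate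
9 | 1-[4-(benzyloxy)phenyl]-2-chloroethanone | O=C(CCl)c1ccc(OCc2ccccc2)cc1 | starting material
10 | (1R)-1-[4-(benzyloxy)phenyl]-2-chloroethanol | O[C@@H](CCl)c1ccc(OCc2ccccc2)cc1 | intermediate
11 | lithium 1-[4-(benzyloxy)phenyl]-2-lithioethan-1-olate, same spatial arrangement as 10 (descriptor becomes S) | [Li]O[C@@H](C[Li])c1ccc(OCc2ccccc2)cc1 | intermediate
12 | dilithium salt of 3-[4-(benzyloxy)phenyl]-1-[4-(benzyloxy)-2-fluorophenyl]-1-[(2R,3R)-3,5,7-tris(benzyloxy)-2-[4-(benzyloxy)phenyl]chroman-8-yl]propane-1,3-diol, 3S at the carbinol that becomes C2, C1 uncontrolled | [Li]O[C@@H](CC(O[Li])(c1ccc(OCc2ccccc2)cc1F)c1c(OCc2ccccc2)cc(OCc2ccccc2)c2c1O[C@H](c1ccc(OCc3ccccc3)cc1)[C@H](OCc1ccccc1)C2)c1ccc(OCc2ccccc2)cc1 | intermediate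
13 | (2S,4RS)-7-(benzyloxy)-2-[4-(benzyloxy)phenyl]-4-[(2R,3R)-3,5,7-tris(benzyloxy)-2-[4-(benzyloxy)phenyl]chroman-8-yl]chroman-4-ol (both C4 epimers) | C(Oc1ccc(cc1)[C@H]1Oc2cc(OCc3ccccc3)ccc2C(O)(c2c(OCc3ccccc3)cc(OCc3ccccc3)c3c2O[C@H](c2ccc(OCc4ccccc4)cc2)[C@H](OCc2ccccc2)C3)C1)c1ccccc1 | intermediate
14 | (2S)-7-(benzyloxy)-2-[4-(benzyloxy)phenyl]-4-[(2R,3R)-3,5,7-tris(benzyloxy)-2-[4-(benzyloxy)phenyl]chroman-8-yl]-2H-chromene | C(Oc1ccc(cc1)[C@H]1Oc2cc(OCc3ccccc3)ccc2C(c2c(OCc3ccccc3)cc(OCc3ccccc3)c3c2O[C@H](c2ccc(OCc4ccccc4)cc2)[C@H](OCc2ccccc2)C3)=C1)c1ccccc1 | intermediate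
15 | C3 monoalkylborane of 16 (BH2 in place of the 3-hydroxyl, trans to both the C2 and the C4 aryl groups) | C(Oc1ccc(cc1)[C@H]1Oc2cc(OCc3ccccc3)ccc2[C@@H](c2c(OCc3ccccc3)cc(OCc3ccccc3)c3c2O[C@H](c2ccc(OCc4ccccc4)cc2)[C@H](OCc2ccccc2)C3)[C@@H]1B)c1ccccc1 | intermediate
16 | (2R,3S,4S)-7-(benzyloxy)-2-[4-(benzyloxy)phenyl]-4-[(2R,3R)-3,5,7-tris(benzyloxy)-2-[4-(benzyloxy)phenyl]chroman-8-yl]chroman-3-ol | C(Oc1ccc(cc1)[C@H]1Oc2cc(OCc3ccccc3)ccc2[C@@H](c2c(OCc3ccccc3)cc(OCc3ccccc3)c3c2O[C@H](c2ccc(OCc4ccccc4)cc2)[C@H](OCc2ccccc2)C3)[C@@H]1O)c1ccccc1 | intermediate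
17 | (2R,3S,4S)-2-(4-hydroxyphenyl)-4-[(2R,3R)-3,5,7-trihydroxy-2-(4-hydroxyphenyl)chroman-8-yl]chroman-3,7-diol | Oc1ccc([C@H]2Oc3cc(O)ccc3[C@@H](c3c(O)cc(O)c4c3O[C@H](c3ccc(O)cc3)[C@H](O)C4)[C@@H]2O)cc1 | target

Total step count: 9
Longest linear sequence: 7 steps (steps 1, 2, 4, 6, 7, 8, 9); steps 3 and 5 are one-step side branches.

Steps most likely to fail

Step 6. The β-oxido alkyllithium may undergo β-elimination before it adds, the radical anion may attack the benzyl ether, addition to the doubly ortho-substituted ketone may be slow, and the fluoride displacement on the electron-rich ring may stall. The fallback sets out from 9 and 8 and returns at 14; it stabilises the carbanion as a sulfone and makes the alkene by Julia olefination. 9 is treated with PhSO2Na in DMF to give 1-[4-(benzyloxy)phenyl]-2-(phenylsulfonyl)ethanone F1, which is reduced with RuCl(p-cymene)[TsDPEN] (enantiomer chosen for the configuration of F2) to (1R)-1-[4-(benzyloxy)phenyl]-2-(phenylsulfonyl)ethanol F2. Its dianion (n-BuLi, 2 equiv, THF, −78 °C) is added to 8 and the adduct is closed with KOt-Bu in DMPU to the 3-(phenylsulfonyl)-2,4-diarylchroman-4-ol F3. Reductive elimination with SmI2 (or sodium amalgam) should then give 14.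

Step 8. Hydroboration of the crowded 1,1-diaryl alkene may be slow, or may add from both faces. The fallback sets out from 10 and 2 and returns at 16; it brings in the C3 oxygen by dihydroxylation and the interflavan bond by Friedel–Crafts coupling. The dianion 11, made from 10 as in step 6, is added to commercial 4-(benzyloxy)-2-fluorobenzaldehyde and closed with KOt-Bu to (2S,4RS)-7-(benzyloxy)-2-[4-(benzyloxy)phenyl]chroman-4-ol F4. Burgess dehydration gives (2S)-7-(benzyloxy)-2-[4-(benzyloxy)phenyl]-2H-chromene F5, and OsO4/N-methylmorpholine N-oxide, adding anti to the C2 aryl group, gives (2R,3S,4S)-7-(benzyloxy)-2-[4-(benzyloxy)phenyl]chroman-3,4-diol F6. TMSOTf in CH2Cl2 at −78 °C ionises the benzylic C4–OH, and C8 of 2 (in excess) should attack trans to the 3-hydroxyl to give 16. This variant is shorter but is kept as a fallback because the position (C8 against C6) and the face of attack are then only preferred, not fixed.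

Step 4. The hindered aryllithium may act as a base towards 6 (removing the proton between fluorine and the benzyloxy group) instead of adding to the amide. The fallback sets out from 3 and returns at 8; it replaces acyl substitution by addition and oxidation. The aryllithium 7 is added at −78 °C to the more electrophilic, commercial 4-(benzyloxy)-2-fluorobenzaldehyde to give [4-(benzyloxy)-2-fluorophenyl][(2R,3R)-3,5,7-tris(benzyloxy)-2-[4-(benzyloxy)phenyl]chroman-8-yl]methanol F7 (both carbinol epimers), which is oxidised to 8 with MnO2 or Dess–Martin periodinane.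

Further compounds
F1 | step 6 | 1-[4-(benzyloxy)phenyl]-2-(phenylsulfonyl)ethanone | O=C(CS(=O)(=O)c1ccccc1)c1ccc(OCc2ccccc2)cc1
F2 | step 6 | (1R)-1-[4-(benzyloxy)phenyl]-2-(phenylsulfonyl)ethanol | O[C@@H](CS(=O)(=O)c1ccccc1)c1ccc(OCc2ccccc2)cc1
F3 | step 6 | (2R)-7-(benzyloxy)-2-[4-(benzyloxy)phenyl]-3-(phenylsulfonyl)-4-[(2R,3R)-3,5,7-tris(benzyloxy)-2-[4-(benzyloxy)phenyl]chroman-8-yl]chroman-4-ol (C3 and C4 uncontrolled) | C(Oc1ccc(cc1)[C@H]1Oc2cc(OCc3ccccc3)ccc2C(O)(c2c(OCc3ccccc3)cc(OCc3ccccc3)c3c2O[C@H](c2ccc(OCc4ccccc4)cc2)[C@H](OCc2ccccc2)C3)C1S(=O)(=O)c1ccccc1)c1ccccc1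
F4 | step 8 | (2S,4RS)-7-(benzyloxy)-2-[4-(benzyloxy)phenyl]chroman-4-ol | C(Oc1ccc(cc1)[C@H]1Oc2cc(OCc3ccccc3)ccc2C(O)C1)c1ccccc1
F5 | step 8 | (2S)-7-(benzyloxy)-2-[4-(benzyloxy)phenyl]-2H-chromene | C(Oc1ccc(cc1)[C@H]1Oc2cc(OCc3ccccc3)ccc2C=C1)c1ccccc1
F6 | step 8 | (2R,3S,4S)-7-(benzyloxy)-2-[4-(benzyloxy)phenyl]chroman-3,4-diol | C(Oc1ccc(cc1)[C@H]1Oc2cc(OCc3ccccc3)ccc2[C@H](O)[C@@H]1O)c1ccccc1
F7 | step 4 | [4-(benzyloxy)-2-fluorophenyl][(2R,3R)-3,5,7-tris(benzyloxy)-2-[4-(benzyloxy)phenyl]chroman-8-yl]methanol | OC(c1ccc(OCc2ccccc2)cc1F)c1c(OCc2ccccc2)cc(OCc2ccccc2)c2c1O[C@H](c1ccc(OCc3ccccc3)cc1)[C@H](OCc1ccccc1)C2
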